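No rate constant is given for this flask, so the reckoning rests on its charges and on two earlier runs that differ in [impurity].

| flask | starting material | free catalyst | impurity | remark | time |
|---|---|---|---|---|---|
| north-west | 0.80 M | 4 mM | 0.39 mM | run made earlier |  |
| north-east | 0.80 M | 4 mM | 1.5 mM | run made earlier |  |
| flask | 0.80 M | 4.0 mM | 0.77 mM |  | 5.0 h |

| run | time / h | target / % | isomer of the product A / % |
|---|---|---|---|
| north-west | 0.250 | 27.6 | 12.6 |
| north-west | 0.833 | 31.6 | 24.6 |
| north-west | 1.33 | 29.9 | 29.7 |
| north-west | 2.00 | 27.6 | 31.2 |
| north-west | 3.00 | 27.3 | 32.2 |
| north-west | 4.00 | 27.4 | 32.5 |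
| north-west | 5.00 | 27.5 | 32.6 |
| north-east | 0.667 | 26.3 | 24.9 |
| north-east | 1.33 | 25.5 | 34.0 |
| north-east | 2.00 | 24.3 | 35.7 |
| north-east | 3.00 | 23.7 | 37.9 |
| north-east | 4.00 | 23.2 | 38.4 |
| north-east | 5.00 | 23.2 | 37.0 |

(readings scatter by 0.5 percentage points)

- ratio of target to isomer of the product A at 30 s
- ratio of target to isomer of the product A at 12 min
- ratio of target to isomer of the product A at 5.0 h
- which of target and isomer of the product A there is more of at 5.0 h



Both runs level off, and the north-east run, charged with more impurity, ends with less target and more isomer of the product A. My reckoning supposes that each impurity removes one free catalyst for good, as a stoichiometric poison, and that the late ratio of target to isomer of the product A goes in step with what remains. The quantity to carry is the surviving share s, one minus charged [impurity] over charged [free catalyst]: 0.807 in the flask, 0.902 north-west and 0.625 north-east.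

The last two readings of each run give late ratios of 0.843 north-west and 0.615 north-east. Scaled by s, the north-west run alone gives 0.755 for the flask, and the north-east run alone gives 0.795. These two ways part by 0.0400, so strict proportion is not exact. The north-west run stands nearer the flask in s, so its figure travels less far and weighs more. Weighting by distance in s, I commit to 0.768, with isomer of the product A ahead. Stretched beyond the late ratios it was made for, the same scaling on the first north-west reading gives a rough 1.96 at 0.250 h, a time later than the asked 12 min.

The forecast gives ratios of 2.9 (1.9 to 6) at 30 s, 2.1 (1.6 to 2.7) at 12 min and 0.75 (0.69 to 0.81) at 5.0 h, with isomer of the product A ahead, on the ground that “the final target/isomer ratio depends on the impurity”. Its late ratio lies a little below mine.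

The flask gives 2.59 at 30 s, 2.00 at 12 min and 0.782 at 5.0 h, each inside its forecast range , with 26.7% target against 34.1% isomer of the product A at the end.

    starting material + free catalyst ⇌ target + free catalyst, rate k1*[starting material]*[free catalyst] forward; the back reaction follows from the equilibrium constant (K = 2.20, k = 0.160 /M/s)
    starting material ⇌ isomer of the product A (K = 2.20, k = 2.00 × 10⁻⁴ /s)
    free catalyst ⇌ dormant form (K = 21.0, k = 3.50 × 10⁻⁴ /s)
    free catalyst + impurity → spent catalyst (k = 170 /M/s)
    target ⇌ isomer of the product B (K = 0.900, k = 2.80 × 10⁻⁴ /s)

At 0.500 h spent catalyst in the flask stands at 19.2% of the catalyst charged, with impurity at 0% of its charge, and one minus s gives 19.3%. A neighbour flask like this one but with [impurity] at 3.10 mM has s of 0.225, which scales the flask's ratio at 5.0 h to 0.218. That neighbour gives 0.247 at 5.0 h, with spent catalyst at 77.5% and 52.2% isomer of the product A against 12.9% target.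

(All runs come from a simulation with constants of no real substance, and the scatter is random.)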